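All runs are simulated for substances that don't exist, noise included.

**Two constants.** The rate constants are hidden, but two can be read from the runs. Substrate has two routes: to target at a[substrate], with a the pseudo-first-order constant of the catalytic round, and into self-condensation product, which grows with [substrate] squared.

common to all: free catalyst 0.2 mol%

| run | substrate | coupling partner | remark | time |
|---|---|---|---|---|
| north | 0.087 M | 2 equiv | run made earlier |  |
| north-west | 0.12 M | 2 equiv | run made earlier |  |
| south-east | 0.19 M | 2 equiv | run made earlier |  |
| Thursday's | 0.087 M | 2.00 equiv | everything together at the start | 15 min |
| Sunday's | 0.087 M | 2.00 equiv (fed, over 12 min) | all else is in the flask from the start; the feed brings no volume worth counting | 15 min |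
| Saturday's | 0.087 M (fed, over 12 min) | 2.00 equiv | all else is in the flask from the start; the feed brings no volume worth counting | 15 min |

- north (time / min: target / %): 1.00: 14.7; 3.00: 29.9; 5.00: 38.5; 8.00: 47.2; 12.0: 48.3; 15.0: 49.6
- north-west (time / min: target / %): 1.33: 19.7; 4.00: 38.4; 6.00: 42.1; 10.0: 48.2; 15.0: 47.3; 20.0: 48.7
- south-east (time / min: target / %): 1.33: 22.6; 4.00: 38.4; 6.00: 41.2; 10.0: 42.3; 15.0: 43.0; 20.0: 44.0

(readings scatter by 1 percentage point)

- percentages count the substrate that a species holds: one self-condensation product counts as two
- reactions considered so far: coupling partner + free catalyst -> catalyst intermediate A; catalyst intermediate A -> catalyst intermediate B; substrate + catalyst intermediate B -> catalyst intermediate C; catalyst intermediate C -> free catalyst + target; 2 substrate -> self-condensation product; 2 catalyst intermediate B <-> resting dimer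

* which flask leads in amount of target, in percent of the substrate charged ("all alike" within 1.5 percentage points) (Thursday's / Sunday's / Saturday's / all alike)
* how much target is there at the end, in percent of the substrate charged: Thursday's
* how much target is there at the end, in percent of the substrate charged: Sunday's
* how much target is there at the end, in percent of the substrate charged: Saturday's

**Crossing level.** The balance of substrate needs one quantity: the crossing level c, the [substrate] at which both routes take equal amounts. At any moment target receives the share c/(c+[substrate]), the selectivity. Charged together at the start, with a and c held constant, a flask ends at the natural log of (one plus x), divided by x, where x is the charge over c. North's last reading of 49.6% calls for x = 2.50, since that gives 50.1%. So c reads as 0.0348 M.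

**A check.** South-east, with its higher charge, is a separate test. An unchanged c predicts 34.2%. At a fixed loading in mol%, catalyst concentration rises with the charge, and a c growing with its square root, as a catalyst stored in the resting dimer gives, predicts 41.9%. The run's last reading of 44.0% lies closer to this second figure than to the first, so the square root is kept.

**Own reckoning.** North's first reading, with mean substrate taken as 0.750 of the charge, reads as a = 0.196 min⁻¹. Saturday's feed brings 0.00725 M min⁻¹, and the steady level, where this equals a[substrate] times (one plus [substrate]/c), is 0.0225 M. So the share during Saturday's feed is 60.8%, more than the 49.6% expected of Thursday's, which repeats north. Sunday's starts with its substrate at the full charge, as Thursday's does, at a share of 28.6%, so this reckoning gives Sunday's no lift over Thursday's.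

**The forecast.** It put Thursday's at 49%, Sunday's at 46% and Saturday's at 59%, with Saturday's leading, on the ground that “feeding substrate keeps s near 0.25 of the charge, suppressing self-condensation”. Its figure for Saturday's comes from its own integration by hand, not from the share reckoned above.

**The result.** Saturday's leads: Thursday's gives 49.8%, Sunday's 34.3% and Saturday's 67.5%.

    coupling partner + free catalyst → catalyst intermediate A (k = 25.6 M⁻¹ s⁻¹)
    catalyst intermediate A → catalyst intermediate B (k = 4.14 s⁻¹)
    substrate + catalyst intermediate B → catalyst intermediate C (k = 64.0 M⁻¹ s⁻¹)
    catalyst intermediate C → free catalyst + target (k = 188 s⁻¹)
    2 substrate → self-condensation product (k = 0.0502 M⁻¹ s⁻¹)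
    2 catalyst intermediate B ⇌ resting dimer, settled at all times (K = 6870 M⁻¹)

**Same reckoning.** At the end of its feed, Saturday's held 22.1% of the substrate charged, where c gives a momentary share of 64.4%; its target and self-condensation product, formed over the whole feed, then stood at 56.4% and 21.5%, a running share of 72.4%. The neighbour is Saturday's with 0.8 mol% of free catalyst, so the square root reckons a and c each twice as large: c = 0.0696 M, a = 0.392 min⁻¹. The reckoned level falls to 0.0152 M and the reckoned share rises to 82.1%. That neighbour ended with 92.0% target and 6.82% self-condensation product.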